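**Retrosynthetic overview**
1. The chromene ring is closed last: acid unmasking of a bis-MOM isoflavan carrying a 1-hydroxy-3-methylbut-2-enyl group at C5' gives the ortho-quinone methide that biosynthesis would reach by oxidising a 5'-prenyl group; oxa-6π electrocyclisation onto 4'-O gives the target.
2. Both C5 units are put on ring B of an (R)-isoflavan by two successive directed ortho-lithiations (C3' with prenyl bromide, then C5' with prenal); ring A is switched off as its 7-phenoxide.
3. The (R)-isoflavan comes from a 7-benzyloxy isoflavone by asymmetric transfer hydrogenation with dynamic kinetic resolution (sets C3), then one hydrogenolysis (removes C4–OH and benzyl).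
4. Ring C comes from a 2'-hydroxychalcone by oxidative 1,2-aryl shift with trivalent thallium (isoflavone-synthase logic) and ring closure; the chalcone comes from a Claisen–Schmidt condensation.
5. Ring order: rings A and B are bought as benzenoids, ring C is formed third, the dimethylpyran ring fourth and last.

Assumption: the stereodescriptor of the given SMILES is read as (3R); the benzyl-protected acetophenone, prenyl bromide and prenal are taken as catalogue chemicals.

**Route**

Step 1
Reactants: 1 2,4-dihydroxybenzaldehyde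
Product: 2 2,4-bis(methoxymethoxy)benzaldehyde
Conditions: NaH (2.4 equiv), MOMCl (2.4 equiv), DMF, 0 °C → rt
Reagents that add atoms: chloromethyl methyl ether (MOMCl), COCCl
Why: Williamson-type O-alkylation (MOM protection) of both phenoxides, NaH in DMF also alkylating the hydrogen-bonded 2-OH; no stereocentre is involved.

Step 2
Reactants: 2 2,4-bis(methoxymethoxy)benzaldehyde; 3 1-[4-(benzyloxy)-2-hydroxyphenyl]ethan-1-one
Product: 4 (E)-1-[4-(benzyloxy)-2-hydroxyphenyl]-3-[2,4-bis(methoxymethoxy)phenyl]prop-2-en-1-one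
Conditions: KOH (50% aq.), EtOH, rt, 36 h; AcOH to pH 6
Reagents that add atoms: none
Why: Claisen–Schmidt aldol condensation, in which the acetophenone enolate adds to the non-enolisable aldehyde and E1cB dehydration gives the favoured E-enone, MOM and benzyl ethers being inert to aqueous KOH.

Step 3
Reactants: 4 (E)-1-[4-(benzyloxy)-2-hydroxyphenyl]-3-[2,4-bis(methoxymethoxy)phenyl]prop-2-en-1-one
Product: 6 7-(benzyloxy)-3-[2,4-bis(methoxymethoxy)phenyl]-4H-chromen-4-one, via dimethyl acetal 5 (not isolated)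
Conditions: Tl(NO3)3·3H2O (1.2 equiv), MeOH/HC(OMe)3 1:1, rt, 3 h; filter, NaHCO3, concentrate; then PPTS (20 mol%), toluene, 5 Å MS, 90 °C
Reagents that add atoms: none
Why: Oxidative 1,2-aryl migration of a chalcone (the laboratory counterpart of isoflavone synthase), in which oxythallation of the enone by trivalent thallium in methanol makes the electron-rich 2,4-dioxygenated aryl group migrate to give β-keto acetal 5, whose two methoxy groups (from methanol) leave again when the free 2'-phenol closes ring C by transacetalisation and elimination under PPTS, an acid too weak to cleave aryl MOM ethers in dry toluene; the racemic centre of 5 becomes sp2.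

Step 4
Reactants: 6 7-(benzyloxy)-3-[2,4-bis(methoxymethoxy)phenyl]-4H-chromen-4-one
Product: 8 (3R,4R)-7-(benzyloxy)-3-[2,4-bis(methoxymethoxy)phenyl]chroman-4-ol, via isoflavanone 7 (not isolated)
Conditions: RuCl[(R,R)-TsDPEN](p-cymene) (3 mol%), HCO2H/Et3N 5:2, EtOAc, 40 °C
Reagents that add atoms: none
Why: Noyori asymmetric transfer hydrogenation with dynamic kinetic resolution, in which Ru–H conjugate reduction gives isoflavanone 7, whose C3 epimerises through the enol under Et3N while the (R,R)-catalyst reduces the ketone to the (4R)-alcohol (same sense as for 4-chromanone) preferentially in the epimer that gives the cis product, so that C3 is set as R here.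

Step 5
Reactants: 8 (3R,4R)-7-(benzyloxy)-3-[2,4-bis(methoxymethoxy)phenyl]chroman-4-ol
Product: 9 (3R)-3-[2,4-bis(methoxymethoxy)phenyl]chroman-7-ol
Conditions: H2 (3 atm), Pd(OH)2/C, EtOH/EtOAc, AcOH (cat.), rt
Reagents that add atoms: none
Why: Catalytic hydrogenolysis cleaves the O-benzyl ether and the electron-rich benzylic C4–OH in one operation while the MOM ethers and C3 (no C–O bond, no enolisable neighbour) are untouched, so the centre stays (3R).

Step 6
Reactants: 9 (3R)-3-[2,4-bis(methoxymethoxy)phenyl]chroman-7-ol; 10 1-bromo-3-methylbut-2-ene (prenyl bromide)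
Product: 12 (3R)-3-[2,4-bis(methoxymethoxy)-3-(3-methylbut-2-en-1-yl)phenyl]chroman-7-ol, via aryllithium 11 (not isolated)
Conditions: n-BuLi (2.3 equiv), THF, 0 °C, 1 h; CuBr·SMe2 (10 mol%), 10 (1.1 equiv), −78 °C → rt; H2O
Reagents that add atoms: none
Why: Directed ortho-metalation, in which the first equivalent of n-BuLi makes the 7-phenoxide (deactivating ring A), the second removes the C3' proton flanked by two chelating OMOM groups, and the aryllithium is alkylated at the primary carbon of prenyl bromide (copper-assisted SN2) without touching C3.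

Step 7
Reactants: 12 (3R)-3-[2,4-bis(methoxymethoxy)-3-(3-methylbut-2-en-1-yl)phenyl]chroman-7-ol; 13 3-methylbut-2-enal (prenal)
Product: 15 (3R)-3-[5-(1-hydroxy-3-methylbut-2-en-1-yl)-2,4-bis(methoxymethoxy)-3-(3-methylbut-2-en-1-yl)phenyl]chroman-7-ol (both carbinol epimers), via aryllithium 14 (not isolated)
Conditions: n-BuLi (2.5 equiv), TMEDA, THF, 0 °C, 2 h; 13 (1.5 equiv), −78 °C; H2O
Reagents that add atoms: none
Why: Second directed ortho-metalation followed by carbonyl 1,2-addition, in which (C3' now being blocked and ring A again a phenoxide) the 4'-OMOM group directs lithiation to C5' and the aryllithium adds to prenal to give the benzylic allylic alcohol as an inconsequential mixture of carbinol epimers.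

Step 8
Reactants: 15 (3R)-3-[5-(1-hydroxy-3-methylbut-2-en-1-yl)-2,4-bis(methoxymethoxy)-3-(3-methylbut-2-en-1-yl)phenyl]chroman-7-ol
Product: 17 (3R)-3-[7-hydroxy-2,2-dimethyl-8-(3-methylbut-2-en-1-yl)-2H-chromen-6-yl]chroman-7-ol, via ortho-quinone methide 16 (not isolated)
Conditions: HCl (0.5 M in MeOH), 0.01 M substrate, N2, rt → 40 °C
Reagents that add atoms: none
Why: Acid cleavage of both MOM acetals and ionisation of the doubly activated carbinol give ortho-quinone methide 16 (the species biosynthesis is presumed to reach by oxidising a 5'-prenyl group), which closes by oxa-6π electrocyclisation onto the only ortho oxygen (4'-O) to give the 2,2-dimethyl-2H-chromene; the carbinol centre is destroyed and C3 is not involved.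

**Compound list**
1 | 2,4-dihydroxybenzaldehyde | O=Cc1ccc(O)cc1O | starting material
2 | 2,4-bis(methoxymethoxy)benzaldehyde | O=Cc1ccc(OCOC)cc1OCOC | intermediate
3 | 1-[4-(benzyloxy)-2-hydroxyphenyl]ethan-1-one | CC(=O)c1ccc(OCc2ccccc2)cc1O | starting material
4 | (E)-1-[4-(benzyloxy)-2-hydroxyphenyl]-3-[2,4-bis(methoxymethoxy)phenyl]prop-2-en-1-one | O=C(/C=C/c1ccc(OCOC)cc1OCOC)c1ccc(OCc2ccccc2)cc1O | intermediate
5 | rac-1-[4-(benzyloxy)-2-hydroxyphenyl]-2-[2,4-bis(methoxymethoxy)phenyl]-3,3-dimethoxypropan-1-one | O=C(C(C(OC)OC)c1ccc(OCOC)cc1OCOC)c1ccc(OCc2ccccc2)cc1O | intermediate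
6 | 7-(benzyloxy)-3-[2,4-bis(methoxymethoxy)phenyl]-4H-chromen-4-one | O=c1c(-c2ccc(OCOC)cc2OCOC)coc2cc(OCc3ccccc3)ccc12 | intermediate
7 | 7-(benzyloxy)-3-[2,4-bis(methoxymethoxy)phenyl]chroman-4-one (C3 epimerising) | O=C1C(c2ccc(OCOC)cc2OCOC)COc2cc(OCc3ccccc3)ccc21 | intermediate
8 | (3R,4R)-7-(benzyloxy)-3-[2,4-bis(methoxymethoxy)phenyl]chroman-4-ol (cis) | O[C@@H]1[C@H](c2ccc(OCOC)cc2OCOC)COc2cc(OCc3ccccc3)ccc21 | intermediate
9 | (3R)-3-[2,4-bis(methoxymethoxy)phenyl]chroman-7-ol | COCOc1ccc([C@@H]2COc3cc(O)ccc3C2)c(OCOC)c1 | intermediate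
10 | 1-bromo-3-methylbut-2-ene (prenyl bromide) | CC(C)=CCBr | starting material
11 | lithium (3R)-3-[3-lithio-2,4-bis(methoxymethoxy)phenyl]chroman-7-olate | COCOc1ccc([C@@H]2COc3cc([O-])ccc3C2)c(OCOC)c1[Li].[Li+] | intermediate
12 | (3R)-3-[2,4-bis(methoxymethoxy)-3-(3-methylbut-2-en-1-yl)phenyl]chroman-7-ol | COCOc1ccc([C@@H]2COc3cc(O)ccc3C2)c(OCOC)c1CC=C(C)C | intermediate
13 | 3-methylbut-2-enal (prenal) | CC(C)=CC=O | starting material
14 | lithium (3R)-3-[5-lithio-2,4-bis(methoxymethoxy)-3-(3-methylbut-2-en-1-yl)phenyl]chroman-7-olate | COCOc1c([Li])cc([C@@H]2COc3cc([O-])ccc3C2)c(OCOC)c1CC=C(C)C.[Li+] | intermediate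
15 | (3R)-3-[5-(1-hydroxy-3-methylbut-2-en-1-yl)-2,4-bis(methoxymethoxy)-3-(3-methylbut-2-en-1-yl)phenyl]chroman-7-ol, carbinol carbon unassigned (both epimers) | COCOc1c(C(O)C=C(C)C)cc([C@@H]2COc3cc(O)ccc3C2)c(OCOC)c1CC=C(C)C | intermediate
16 | 3-hydroxy-4-[(3R)-7-hydroxychroman-3-yl]-2-(3-methylbut-2-en-1-yl)-6-(3-methylbut-2-en-1-ylidene)cyclohexa-2,4-dien-1-one (ortho-quinone methide) | O=C1C(=CC=C(C)C)C=C([C@@H]2COc3cc(O)ccc3C2)C(O)=C1CC=C(C)C | intermediate
17 | (3R)-3-[7-hydroxy-2,2-dimethyl-8-(3-methylbut-2-en-1-yl)-2H-chromen-6-yl]chroman-7-ol | CC(C)=CCc1c(O)c([C@@H]2COc3cc(O)ccc3C2)cc2c1OC(C)(C)C=C2 | target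

**Count and risks**
Total step count: 8. Longest linear sequence: 8 steps (1 → 17).

Most likely to fail:

Step 3. The MOM ethers may not survive ring closure, or the acetal may close sluggishly under the weak acid. Fallback, setting out from 4 and coming back at 6: give up MOM retention. After the same oxidation with trivalent thallium, the crude acetal 5 is heated in methanolic HCl, which closes ring C and strips both MOM groups to give 7-(benzyloxy)-3-(2,4-dihydroxyphenyl)-4H-chromen-4-one F1. This is re-protected with MOMCl and NaH in DMF to return to 6, at the cost of one extra step.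

Step 7. Lithiation at C5' may be slow or unselective (ring A C8, the benzylic prenyl CH2), or prenal may be enolised. Fallback, setting out from 12 and coming back at 17: leave organolithium chemistry for a phenol–enal condensation.
- The 7-OH of 12 is acylated (NaH, pivaloyl chloride, THF) to (3R)-3-[2,4-bis(methoxymethoxy)-3-(3-methylbut-2-en-1-yl)phenyl]chroman-7-yl pivalate F2.
- The MOM ethers are removed (HCl, MeOH, rt) to give (3R)-3-[2,4-dihydroxy-3-(3-methylbut-2-en-1-yl)phenyl]chroman-7-yl pivalate F3.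
- F3 is condensed with prenal 13 (ethylenediammonium diacetate cat., toluene, 110 °C). Only C5' is free and activated, and ring A has no free phenol, so the product is (3R)-3-[7-hydroxy-2,2-dimethyl-8-(3-methylbut-2-en-1-yl)-2H-chromen-6-yl]chroman-7-yl pivalate F4.
- K2CO3 in MeOH then frees 17.

Step 8. The cationic cascade may give oligomers by intermolecular attack of ring A on the quinone methide, or acid may cyclise the 3'-prenyl group onto the 2'-OH. Fallback, setting out from 15 and coming back at 17: close the ring by conjugate addition instead of through the quinone methide.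
- MnO2 in CH2Cl2 oxidises the carbinol to 1-{5-[(3R)-7-hydroxychroman-3-yl]-2,4-bis(methoxymethoxy)-3-(3-methylbut-2-en-1-yl)phenyl}-3-methylbut-2-en-1-one F5.
- Methanolic HCl removes the MOM groups, and the 4'-OH adds to the enone (oxa-Michael) to give 7-hydroxy-6-[(3R)-7-hydroxychroman-3-yl]-2,2-dimethyl-8-(3-methylbut-2-en-1-yl)chroman-4-one F6.
- NaBH4 in MeOH gives 6-[(3R)-7-hydroxychroman-3-yl]-2,2-dimethyl-8-(3-methylbut-2-en-1-yl)chromane-4,7-diol F7.
- Mild dehydration of F7 (p-TsOH cat., toluene, 50 °C) gives 17.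

**Further compounds**
F1 | step 3 | 7-(benzyloxy)-3-(2,4-dihydroxyphenyl)-4H-chromen-4-one | O=c1c(-c2ccc(O)cc2O)coc2cc(OCc3ccccc3)ccc12
F2 | step 7 | (3R)-3-[2,4-bis(methoxymethoxy)-3-(3-methylbut-2-en-1-yl)phenyl]chroman-7-yl pivalate | COCOc1ccc([C@@H]2COc3cc(OC(=O)C(C)(C)C)ccc3C2)c(OCOC)c1CC=C(C)C
F3 | step 7 | (3R)-3-[2,4-dihydroxy-3-(3-methylbut-2-en-1-yl)phenyl]chroman-7-yl pivalate | CC(C)=CCc1c(O)ccc([C@@H]2COc3cc(OC(=O)C(C)(C)C)ccc3C2)c1O
F4 | step 7 | (3R)-3-[7-hydroxy-2,2-dimethyl-8-(3-methylbut-2-en-1-yl)-2H-chromen-6-yl]chroman-7-yl pivalate | CC(C)=CCc1c(O)c([C@@H]2COc3cc(OC(=O)C(C)(C)C)ccc3C2)cc2c1OC(C)(C)C=C2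
F5 | step 8 | 1-{5-[(3R)-7-hydroxychroman-3-yl]-2,4-bis(methoxymethoxy)-3-(3-methylbut-2-en-1-yl)phenyl}-3-methylbut-2-en-1-one | COCOc1c(C(=O)C=C(C)C)cc([C@@H]2COc3cc(O)ccc3C2)c(OCOC)c1CC=C(C)C
F6 | step 8 | 7-hydroxy-6-[(3R)-7-hydroxychroman-3-yl]-2,2-dimethyl-8-(3-methylbut-2-en-1-yl)chroman-4-one | CC(C)=CCc1c(O)c([C@@H]2COc3cc(O)ccc3C2)cc2c1OC(C)(C)CC2=O
F7 | step 8 | 6-[(3R)-7-hydroxychroman-3-yl]-2,2-dimethyl-8-(3-methylbut-2-en-1-yl)chromane-4,7-diol (both C4 epimers) | CC(C)=CCc1c(O)c([C@@H]2COc3cc(O)ccc3C2)cc2c1OC(C)(C)CC2O
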